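Atom numbers C1–C10 used throughout: C1 is the methyl-bearing quaternary ring-fusion carbon, C2 and C6 are the angelate carbons, C3 is the ring CH2, C4 is the isopropyl carbinol, C5 is the ring-fusion CH, and C7–C10 complete the seven-membered ring (C8 carries methyl, C8=C9 is the alkene).

## The problem

The target is a trans-fused bicyclo[5.3.0]decene in which a cyclopentane (C1–C5) carrying three oxygens shares the C1–C5 bond with a cycloheptene (C1, C5–C10). Five stereocentres on adjacent carbons have to be set: quaternary C1, the secondary angelate carbons C2 and C6, the tertiary carbinol C4 and the ring-fusion carbon C5. C1 has no neighbour that could control it and must be set absolutely, and C5 must end trans to the C1 methyl group. Once that ring fusion exists, C4 follows from the ring closure, and the C4 hydroxyl, which is 1,3 to both C2 and C6, can direct hydride to both carbons. The angelates isomerise to tiglates under base, nucleophiles or heat and must come last. The tertiary C4 hydroxyl is β to any C2 or C6 carbonyl and invites retro-aldol cleavage and dehydration. The C8=C9 alkene is β,γ to a C6 carbonyl, so C7 is more acidic than C5; base would move the alkene into conjugation before it epimerised C5, and C5 therefore has to be right when it is made. The feature that opens the route is that the seven-membered ring, with methyls on C1 and C8, oxygen on C6 and the C8=C9 alkene, is 2,5-dimethylanisole plus one carbon (C5), and that it arrives as a C5=C1 enone across which C2–C3 and C4 with its isopropyl group can be added in one operation.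

## Retrosynthesis

**Esters.** The two ester C–O bonds of target 27 are cut first, one after the other through monoester 26, giving triol 23 and two molecules of angelic acid 24. An angelate is at risk of Z to E isomerisation under enolate chemistry, basic fluoride or nucleophiles, so the esters are best introduced last. Triol 23 keeps all five stereocentres; the forward step must acylate two hindered secondary hydroxyls, leave the tertiary one alone and keep the Z geometry.

**C2–H and C6–H.** Both carbinols of 23 are taken back to the ketones of diketol 22. The argument for cutting both at once is that each carbonyl is β to the C4 hydroxyl, so one directing group can set both centres in the same sense. Setting them separately by outside reagents would need two more protecting groups. Diketol 22 has three stereocentres instead of five; the forward reaction must deliver hydride from the C4 oxygen to both carbonyl groups.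

**C3–C4.** The β-hydroxy ketone C2(=O)–C3–C4(OH) in 22 is an aldol retron, so the five-membered ring is opened at C3–C4. A cut at C1–C2 or C4–C5 would make a ring closure create the quaternary centre or the congested C4–C5 bond. C6 cannot be a ketone during this closure, because C5 would then sit between two carbonyl groups; it is carried as a silyl ether (20, 21) and reoxidised afterwards. The precursor is monocyclic diketone 18, whose acetyl and isobutyryl arms are trans across C1–C5. The forward step needs the enolate of the methyl ketone only and must stop before dehydration.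

**Functional group changes.** No skeletal bond is cut between 18 and 10. The acetyl group of 18 comes from a vinyl group (17) and the C4 ketone from the carbinol (16). The oxidation levels of C4 and C6 are exchanged by a Tishchenko step (10 to 11, then 12, 15, 16), which tells the two oxygens apart without base. The vinyl group comes from a 1-silylvinyl group (12 to 14 to 15), whose silicon was needed in the key step and is removed by hydroboration and elimination because acid would attack the C8=C9 alkene.

**C1–C2 and C4–C5 (key cut).** Aldol 10 is opened to dienone 5, trimethylsilylacetylene 6 and isobutyraldehyde 7. This cut uses the only reactive group of 5, makes the quaternary centre by catalysis and attaches every carbon of the five-membered ring in one step. A stepwise alkylation at C5 of a preformed ketone would deprotonate at C7 instead. The vinyl unit is delivered as its 1-trimethylsilyl derivative for two reasons. Plain vinyl is the least documented nucleophile for this reaction class. Plain vinyl and methyl are also of about the same size, so the aldehyde would enter C5 from either face. The forward reaction must control the enantioface at C1, the face at C5, and 1,4- against 1,2-addition, and must spare the skipped diene.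

**C5 insertion.** Dienone 5 goes back through bromodienone 4 and dibromocyclopropane 3 to diene 2 and 2,5-dimethylanisole 1. The bonds cut are C5–C6 and C5–C1, that is, the carbon inserted between the methoxy-bearing and the methyl-bearing arene carbons. The arene already carries the right substitution pattern, and no other route to a 3,6-dimethylcycloheptadienone is as short. The forward steps rely on Birch regiochemistry, carbene addition to the enol ether bond only, and electrocyclic ring opening.

## Roads not taken

**Alternative 1:** The cut is C1–C5, made by ring contraction. The cyclohexene of (R)-terpinen-4-ol A1 supplies C4 with its hydroxyl and isopropyl group. After C1 has been made quaternary and C2 oxygenated, diazo ketone A2 is irradiated in an alcohol; C1 migrates with retention from the carbonyl carbon C6 to the carbene carbon C5 (Wolff rearrangement) and the ketene is trapped as cyclopentane ester A3.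
- Merits: C4 is bought rather than made, no catalyst is needed for absolute configuration, and the migration is stereospecific at C1.
- Weak points: A3 holds only the five-membered ring. The seven-membered ring with its trisubstituted alkene must still be grown from the allyl group and the ester carbon. C5 is set by protonation of a ketene-derived enol. Forcing a quaternary centre and an oxygen onto A1 before diazo transfer is long.
- Comparison: at C4 this road is better than the chosen one, which creates C4 in the closure of step 13 under substrate control. The chosen plan sets against this a seven-membered ring that comes complete from an arene in four steps.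

**Alternative 2:** The cuts are C5–C6 and C1–C10 on silyloxy cyclopentenone A4. A metallated dithiane adds to C5 anti to the silyloxy group and the enolate is alkylated at C1 by a Z allylic halide, giving cyclopentanone A5.
- Merits: the trans relation of C5 and C1 follows from anti addition and anti alkylation on a five-membered ring. This is a firmer basis than the size argument on which the chosen plan rests at C5. The Z alkene is fixed before ring closure.
- Weak points: C-alkylation of a fully substituted enolate competes with proton transfer and with β-elimination of the silyloxy group. The seven-membered ring still has to close by dithiane alkylation. The isopropyl group must later be added to a C4 ketone with facial control.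
- Comparison: the chosen plan has more doubt at C5 but needs no medium-ring closure and far fewer steps after its key step.

**Alternative 3:** The cuts are C6–C7 and C1–C10. Cr(CO)5 carbene complex A7 cyclopropanates the 1,1-disubstituted double bond of isoprene A6, and the cis-divinylcyclopropane undergoes Cope rearrangement to enol ether A8.
- Merits: it is the most convergent of the four roads and places the C8=C9 alkene and the C6 oxygen in the ring-forming step, with C2 and C4 already present.
- Weak points: quaternary C1 is set in the rearrangement by the neighbouring silyloxy group alone. C5 is sp2 in A8, so the trans ring fusion must be made afterwards by protonation next to a fully substituted C4. Alkenyl carbene complexes prefer the less substituted diene terminus, the opposite of what is required. Chromium is stoichiometric.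
- Comparison: in convergence and alkene placement this road is better. The chosen plan sets against it catalytic control of C1 and a C5 centre fixed before the five-membered ring closes.

Key step: step 5

## Route

Remark on the chemistry: the aldol of step 5 is drawn as the anti adduct expected from a closed transition state, and its C4 epimer, the C6 carbinol epimers that follow from it in step 6 and the C2 epimers of 13 and 14 take the same route, because these centres are later destroyed (steps 9, 11 and 15); in step 17 the first acyl transfer is drawn at the C6 hydroxyl, and the C2 monoester, should it form first, is carried to the same bis-ester in the same flask.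

Step 1
Reactants: 1 2,5-dimethylanisole
Product: 2 1-methoxy-2,5-dimethylcyclohexa-1,4-diene
Conditions: Li, NH3(l), THF, t-BuOH, −78 → −33 °C
Reagents that add atoms: none
Why: Birch reduction; the two protons go to C3 and C6 of the arene, which leaves the methoxy and both methyl groups on sp2 carbons; no stereocentre forms.

Step 2
Reactants: 2 1-methoxy-2,5-dimethylcyclohexa-1,4-diene
Product: 3 7,7-dibromo-1-methoxy-3,6-dimethylbicyclo[4.1.0]hept-3-ene (racemic)
Conditions: CHBr3, KOt-Bu, pentane, −20 → 0 °C
Reagents that add atoms: bromoform BrC(Br)Br
Why: Dibromocarbene (α-elimination of bromoform) is electrophilic and adds in a cheletropic cis fashion to the tetrasubstituted enol ether bond rather than to the trisubstituted alkene; the two new centres become sp2 again in step 3.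

Step 3
Reactants: 3 7,7-dibromo-1-methoxy-3,6-dimethylbicyclo[4.1.0]hept-3-ene
Product: 4 2-bromo-3,6-dimethylcyclohepta-2,5-dien-1-one
Conditions: AgNO3, CaCO3, acetone/H2O 4:1, rt
Reagents that add atoms: water O
Why: Silver-assisted loss of the endo bromide is concerted with disrotatory opening of the cyclopropane bond between the methoxy and methyl carbons (ring enlargement of an alkoxy gem-dibromocyclopropane); the methoxy-stabilised 2-bromoallyl cation is hydrolysed to the α-bromo enone and the remote alkene stays skipped.

Step 4
Reactants: 4 2-bromo-3,6-dimethylcyclohepta-2,5-dien-1-one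
Product: 5 3,6-dimethylcyclohepta-2,5-dien-1-one
Conditions: Bu3SnH, AIBN (cat.), benzene, 80 °C
Reagents that add atoms: none
Why: Radical-chain hydrodebromination; the stannyl radical abstracts the carbonyl-activated vinylic bromine and the vinyl radical takes hydrogen from Bu3SnH; the neutral medium keeps the 2,5-diene out of conjugation.

Step 5
Reactants: 5 3,6-dimethylcyclohepta-2,5-dien-1-one; 6 trimethylsilylacetylene; 7 isobutyraldehyde
Product: 10 2-(1-hydroxy-2-methylpropyl)-3,6-dimethyl-3-[1-(trimethylsilyl)vinyl]cyclohept-5-en-1-one (side chain at C2 cis to the 3-methyl group; anti aldol), via vinylalane 8 (not isolated), via aluminium enolate 9 (not isolated)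
Conditions: 6, i-Bu2AlH, hexanes, 55 °C; then Cu(OTf)2 (5 mol%), chiral sulfonate-bearing imidazolinium salt (5 mol%), 5, THF, −78 → −30 °C; then 7, −78 → −40 °C; aq. potassium sodium tartrate
Reagents that add atoms: none
Why: Three-component conjugate addition–aldol: cis-hydroalumination of 6 puts aluminium on the silicon-bearing carbon (8); the vinyl group passes to the chiral carbene–copper catalyst formed in the flask, adds to C1, the β-carbon of the only enone of 5 (oxidative addition, then reductive elimination at trivalent copper), and leaves the regiodefined C5=C6 aluminium enolate 9, which adds to 7 through a closed six-membered transition state. The closest known reaction type is the carbene–copper-catalysed enantioselective conjugate addition of silicon-substituted vinylaluminium reagents to β-methylcycloalkenones, which builds vinyl-bearing quaternary centres, joined to aldehyde capture of a conjugate-addition enolate. No ring closes; the step forms C1–C2 and C4–C5. C1 is set by the ligand, whose enantiomer is chosen so that the vinyl unit enters the face drawn. C5 is set by the substrate: the aldehyde enters anti to the larger C1 substituent, the silylvinyl group, and therefore cis to the methyl group; this is what the silyl spectator is for, since plain vinyl and methyl are of like size and C5 cannot be corrected later. The C4 carbinol is expected anti and is of no consequence. The step needs 1,4- over 1,2-addition (soft copper nucleophile) and attack at one alkene only (C8=C9 is not conjugated), and the weakly basic alane spares the doubly allylic C10 protons.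

Step 6
Reactants: 10 aldol from step 5; 7 isobutyraldehyde
Product: 11 2-(1-isobutyryloxy-2-methylpropyl)-3,6-dimethyl-3-[1-(trimethylsilyl)vinyl]cyclohept-5-en-1-ol (1-hydroxyl anti to the side-chain oxygen)
Conditions: 7 (5 equiv), SmI2 (20 mol%), THF, −10 °C
Reagents that add atoms: none
Why: Evans–Tishchenko reaction; the samarium-bound hemiacetal of the C4 hydroxyl with 7 transfers hydride to C6 within a chair-like array, giving the 1,3-anti diol with the C4 oxygen acylated and the C6 hydroxyl free; the C6 configuration does not matter (reoxidised in step 15), and the two oxygens are told apart without base.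

Step 7
Reactants: 11 diol monoisobutyrate
Product: 12 tert-butyldimethylsilyl ether of 11
Conditions: TBSOTf, 2,6-lutidine, CH2Cl2, −78 → 0 °C
Reagents that add atoms: tert-butyldimethylsilyl triflate CC(C)(C)[Si](C)(C)OS(=O)(=O)C(F)(F)F
Why: Silylation of the hindered secondary C6 hydroxyl with the reactive silyl triflate; the hindered base prevents acyl migration and protodesilylation.

Step 8
Reactants: 12 silyl ether
Product: 14 1-{7-(tert-butyldimethylsilyloxy)-2-[2-hydroxy-1-(trimethylsilyl)ethyl]-2,5-dimethylcyclohept-4-en-1-yl}-2-methylpropyl isobutyrate, via alkylborane 13 (not isolated)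
Conditions: 9-BBN, THF, 0 → 40 °C; then NaOH, H2O2, 0 °C
Reagents that add atoms: hydrogen peroxide OO
Why: Hydroboration–oxidation; 9-BBN adds to the 1,1-disubstituted vinylsilane with boron on the terminal carbon and is far slower with the trisubstituted ring alkene; oxidation with retention gives the β-hydroxysilane, whose new centre at C2 is lost in step 9.

Step 9
Reactants: 14 β-hydroxysilane
Product: 15 1-[7-(tert-butyldimethylsilyloxy)-2,5-dimethyl-2-vinylcyclohept-4-en-1-yl]-2-methylpropyl isobutyrate
Conditions: KH, THF, 0 °C
Reagents that add atoms: none
Why: Peterson elimination; the potassium alkoxide attacks silicon and syn-elimination of silanolate gives the vinyl group; steps 8 and 9 together remove silicon without the acid that would protonate the C8=C9 alkene.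

Step 10
Reactants: 15 vinyl isobutyrate
Product: 16 1-[7-(tert-butyldimethylsilyloxy)-2,5-dimethyl-2-vinylcyclohept-4-en-1-yl]-2-methylpropan-1-ol
Conditions: i-Bu2AlH, CH2Cl2, −78 °C; aq. potassium sodium tartrate
Reagents that add atoms: none
Why: Reductive cleavage of the hindered ester at low temperature; silyl ether and alkenes are inert, and the aluminium alkoxide does not promote silyl migration.

Step 11
Reactants: 16 vinyl alcohol
Product: 17 1-[7-(tert-butyldimethylsilyloxy)-2,5-dimethyl-2-vinylcyclohept-4-en-1-yl]-2-methylpropan-1-one
Conditions: Dess–Martin periodinane, NaHCO3, CH2Cl2, 0 °C → rt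
Reagents that add atoms: none
Why: Dess–Martin oxidation of the secondary C4 carbinol under buffered, non-enolising conditions, which keep C5 (now α to a ketone) intact; the C4 epimers converge.

Step 12
Reactants: 17 vinyl ketone
Product: 18 1-[2-acetyl-7-(tert-butyldimethylsilyloxy)-2,5-dimethylcyclohept-4-en-1-yl]-2-methylpropan-1-one (acetyl and isobutyryl trans)
Conditions: PdCl2 (10 mol%), CuCl, O2 (1 atm), DMF/H2O 7:1, rt
Reagents that add atoms: water O
Why: Tsuji–Wacker oxidation; Markovnikov hydroxypalladation of the monosubstituted vinyl group gives the methyl ketone, and the trisubstituted C8=C9 alkene does not react under these conditions.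

Step 13
Reactants: 18 1,4-diketone
Product: 20 4-(tert-butyldimethylsilyloxy)-3-hydroxy-6,8a-dimethyl-3-(propan-2-yl)-2,3,3a,4,5,8-hexahydroazulen-1(8aH)-one (trans-fused; 3-hydroxyl cis to the 8a-methyl group), via lithium enolate 19 (not isolated)
Conditions: LiN(i-Pr)2, THF, −78 → −40 °C; AcOH, −78 °C
Reagents that add atoms: none
Why: Intramolecular aldol addition of the kind that opens the cyclopentenone annulation of 1,4-diketones; kinetic deprotonation takes place at the acetyl methyl group, and C3 adds to the C4 ketone held trans to it across C1–C5, which gives the trans ring fusion. The isopropyl group takes the face of H5, away from the axial C1 methyl group and the C6 substituent, so the C4 hydroxyl ends cis to the C1 methyl group; the cold acidic quench forestalls retro-aldol cleavage and dehydration.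

Step 14
Reactants: 20 silylated ketol
Product: 21 3,4-dihydroxy-6,8a-dimethyl-3-(propan-2-yl)-2,3,3a,4,5,8-hexahydroazulen-1(8aH)-one
Conditions: HF·pyridine, pyridine, THF, 0 °C → rt
Reagents that add atoms: none
Why: Fluoride cleavage of the secondary silyl ether under buffered acidic conditions, which a β-hydroxy ketone tolerates, whereas basic fluoride would invite retro-aldol cleavage.

Step 15
Reactants: 21 dihydroxy ketone
Product: 22 3-hydroxy-6,8a-dimethyl-3-(propan-2-yl)-2,3,3a,5,8,8a-hexahydroazulene-1,4-dione (trans-fused)
Conditions: Dess–Martin periodinane, NaHCO3, CH2Cl2, 0 °C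
Reagents that add atoms: none
Why: Dess–Martin oxidation of the only secondary alcohol (the tertiary C4 hydroxyl cannot be oxidised); the neutral medium avoids epimerisation at C5 and migration of the β,γ alkene, and the C6 epimers converge.

Step 16
Reactants: 22 diketol
Product: 23 (1S,3R,3aS,4S,8aR)-6,8a-dimethyl-3-(propan-2-yl)-1,2,3,3a,4,5,8,8a-octahydroazulene-1,3,4-triol
Conditions: Me4NBH(OAc)3, MeCN/AcOH 1:1, −30 → −20 °C
Reagents that add atoms: none
Why: Evans–Saksena reduction; the C4 hydroxyl exchanges an acetate on boron and delivers hydride intramolecularly to both β-carbonyl groups. On the cyclopentane this puts the C2 hydroxyl trans to the C4 hydroxyl; at C6 the chair-like six-membered delivery, with the O4–C4–C5–C6 torsion fixed by the trans ring fusion, brings hydride to the face of the C4 branch, so the C6 hydroxyl ends cis to H5. The free reagent does not reduce ketones at this temperature.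

Step 17
Reactants: 23 triol; 24 angelic acid
Product: 27 (1S,3R,3aS,4S,8aR)-3-hydroxy-6,8a-dimethyl-3-(propan-2-yl)-1,2,3,3a,4,5,8,8a-octahydroazulene-1,4-diyl bis[(2Z)-2-methylbut-2-enoate] (target CNP0303897.1), via mixed anhydride 25 (not isolated), via C6 monoangelate 26 (not isolated)
Conditions: 24 (4 equiv), 2,4,6-trichlorobenzoyl chloride (4 equiv), Et3N, toluene, rt; then 23, toluene, 75 °C
Reagents that add atoms: angelic acid (second equivalent) C/C=C(/C)C(=O)O
Why: Yamaguchi-type acylation run as two successive acyl transfers in one flask, each consuming one molecule of mixed anhydride 25, so that two molecules of 24 end up in the product; the C6 hydroxyl is expected to react first (26) and the neopentyl C2 hydroxyl second. No nucleophilic catalyst adds to the unsaturated acyl group, which suppresses Z to E isomerisation to tiglate, and the tertiary C4 hydroxyl is too hindered to react.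

## Compound list

1 | 2,5-dimethylanisole | COc1cc(C)ccc1C | starting material
2 | 1-methoxy-2,5-dimethylcyclohexa-1,4-diene | COC1=C(C)CC=C(C)C1 | intermediate
3 | 7,7-dibromo-1-methoxy-3,6-dimethylbicyclo[4.1.0]hept-3-ene (racemic; cis fusion is the only possibility) | COC12CC(C)=CCC1(C)C2(Br)Br | intermediate
4 | 2-bromo-3,6-dimethylcyclohepta-2,5-dien-1-one | O=C1CC(C)=CCC(C)=C1Br | intermediate
5 | 3,6-dimethylcyclohepta-2,5-dien-1-one | CC1=CC(=O)CC(C)=CC1 | intermediate
6 | trimethylsilylacetylene | C#C[Si](C)(C)C | starting material
7 | isobutyraldehyde | CC(C)C=O | starting material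
8 | diisobutyl[1-(trimethylsilyl)vinyl]alane | C=C([Si](C)(C)C)[Al](CC(C)C)CC(C)C | intermediate
9 | diisobutylaluminium C5=C6 enolate of the conjugate adduct | CC(C)C[Al](CC(C)C)OC1=C[C@](C)(C(=C)[Si](C)(C)C)CC=C(C)C1 | intermediate
10 | 2-(1-hydroxy-2-methylpropyl)-3,6-dimethyl-3-[1-(trimethylsilyl)vinyl]cyclohept-5-en-1-one (side chain cis to 3-methyl; anti aldol) | O=C1CC(C)=CC[C@@](C)(C(=C)[Si](C)(C)C)[C@@H]1[C@H](O)C(C)C | intermediate
11 | 2-(1-isobutyryloxy-2-methylpropyl)-3,6-dimethyl-3-[1-(trimethylsilyl)vinyl]cyclohept-5-en-1-ol (1,3-anti) | O[C@@H]1CC(C)=CC[C@@](C)(C(=C)[Si](C)(C)C)[C@@H]1[C@H](OC(=O)C(C)C)C(C)C | intermediate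
12 | tert-butyldimethylsilyl ether of 11 | CC(C)(C)[Si](C)(C)O[C@@H]1CC(C)=CC[C@@](C)(C(=C)[Si](C)(C)C)[C@@H]1[C@H](OC(=O)C(C)C)C(C)C | intermediate
13 | 9-BBN adduct of 12 (boron on the terminal carbon) | CC(C)(C)[Si](C)(C)O[C@@H]1CC(C)=CC[C@@](C)(C(CB2C3CCCC2CCC3)[Si](C)(C)C)[C@@H]1[C@H](OC(=O)C(C)C)C(C)C | intermediate
14 | β-hydroxysilane: 2-[2-hydroxy-1-(trimethylsilyl)ethyl] analogue of 12 | CC(C)(C)[Si](C)(C)O[C@@H]1CC(C)=CC[C@@](C)(C(CO)[Si](C)(C)C)[C@@H]1[C@H](OC(=O)C(C)C)C(C)C | intermediate
15 | 1-[7-(tert-butyldimethylsilyloxy)-2,5-dimethyl-2-vinylcyclohept-4-en-1-yl]-2-methylpropyl isobutyrate | CC(C)(C)[Si](C)(C)O[C@@H]1CC(C)=CC[C@@](C)(C=C)[C@@H]1[C@H](OC(=O)C(C)C)C(C)C | intermediate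
16 | 1-[7-(tert-butyldimethylsilyloxy)-2,5-dimethyl-2-vinylcyclohept-4-en-1-yl]-2-methylpropan-1-ol | CC(C)(C)[Si](C)(C)O[C@@H]1CC(C)=CC[C@@](C)(C=C)[C@@H]1[C@H](O)C(C)C | intermediate
17 | 1-[7-(tert-butyldimethylsilyloxy)-2,5-dimethyl-2-vinylcyclohept-4-en-1-yl]-2-methylpropan-1-one | CC(C)(C)[Si](C)(C)O[C@@H]1CC(C)=CC[C@@](C)(C=C)[C@@H]1C(=O)C(C)C | intermediate
18 | 1-[2-acetyl-7-(tert-butyldimethylsilyloxy)-2,5-dimethylcyclohept-4-en-1-yl]-2-methylpropan-1-one | CC(C)(C)[Si](C)(C)O[C@@H]1CC(C)=CC[C@@](C)(C(C)=O)[C@@H]1C(=O)C(C)C | intermediate
19 | lithium enolate of the acetyl group of 18 | CC(C)(C)[Si](C)(C)O[C@@H]1CC(C)=CC[C@@](C)(C(=C)O[Li])[C@@H]1C(=O)C(C)C | intermediate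
20 | 4-(tert-butyldimethylsilyloxy)-3-hydroxy-6,8a-dimethyl-3-(propan-2-yl)-2,3,3a,4,5,8-hexahydroazulen-1(8aH)-one (trans-fused; 3-OH cis to 8a-methyl) | CC(C)(C)[Si](C)(C)O[C@@H]1CC(C)=CC[C@@]2(C)C(=O)C[C@@](O)(C(C)C)[C@H]12 | intermediate
21 | 3,4-dihydroxy-6,8a-dimethyl-3-(propan-2-yl)-2,3,3a,4,5,8-hexahydroazulen-1(8aH)-one | O[C@@H]1CC(C)=CC[C@@]2(C)C(=O)C[C@@](O)(C(C)C)[C@H]12 | intermediate
22 | 3-hydroxy-6,8a-dimethyl-3-(propan-2-yl)-2,3,3a,5,8,8a-hexahydroazulene-1,4-dione (trans-fused) | O=C1CC(C)=CC[C@@]2(C)C(=O)C[C@@](O)(C(C)C)[C@H]12 | intermediate
23 | (1S,3R,3aS,4S,8aR)-6,8a-dimethyl-3-(propan-2-yl)-1,2,3,3a,4,5,8,8a-octahydroazulene-1,3,4-triol | O[C@H]1CC(C)=CC[C@@]2(C)[C@@H](O)C[C@@](O)(C(C)C)[C@H]12 | intermediate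
24 | angelic acid, (2Z)-2-methylbut-2-enoic acid | C/C=C(/C)C(=O)O | starting material
25 | angelic 2,4,6-trichlorobenzoic anhydride | C/C=C(/C)C(=O)OC(=O)c1c(Cl)cc(Cl)cc1Cl | intermediate
26 | (1S,3R,3aS,4S,8aR)-1,3-dihydroxy-6,8a-dimethyl-3-(propan-2-yl)-1,2,3,3a,4,5,8,8a-octahydroazulen-4-yl (2Z)-2-methylbut-2-enoate (C6 monoangelate; C2 hydroxyl free) | C/C=C(/C)C(=O)O[C@H]1CC(C)=CC[C@@]2(C)[C@@H](O)C[C@@](O)(C(C)C)[C@H]12 | intermediate
27 | (1S,3R,3aS,4S,8aR)-3-hydroxy-6,8a-dimethyl-3-(propan-2-yl)-1,2,3,3a,4,5,8,8a-octahydroazulene-1,4-diyl bis[(2Z)-2-methylbut-2-enoate] | C/C=C(/C)C(=O)O[C@H]1CC(C)=CC[C@@]2(C)[C@@H](OC(=O)/C(C)=C\C)C[C@@](O)(C(C)C)[C@H]12 | target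

## Step count and least certain steps

Total step count: 17. Longest linear sequence: 17 steps (1 to 27); 6, 7 and 24 are commercial and enter at steps 5, 6 and 17.

**Step 5 (key step).** Three things may go wrong. The capture of the crowded aluminium enolate by a branched aldehyde may be slow or reverse, so that only the conjugate adduct is obtained. Facial discrimination at C5 may be lower than the size difference suggests. Enantioface control may drop on a seven-membered skipped dienone. For the first case the fallback separates the two bond formations. From 5 the same conjugate addition is run, but the enolate is trapped with silyl triflate as the trimethylsilyl enol ether F1. MeLi then regenerates the regiodefined lithium enolate, which adds to 7 at −78 °C and returns to the route at 10. If the C5 ratio is poor, the minor epimer is removed at 18, where acetyl and methyl make the epimers clearly different.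

**Step 8.** Hydroboration next to a quaternary carbon may be slow, and at the temperature then needed chemoselectivity against the C8=C9 alkene may be lost. The fallback removes silicon by electrophilic substitution instead. From 12, iododesilylation with N-iodosuccinimide in acetonitrile gives the 1-iodovinyl compound F2. Hydrodehalogenation of F2 with Bu3SnH and Pd(PPh3)4 (zerovalent palladium) returns to the route at 15.

**Step 13.** The closure has an endocyclic enolate and is geometrically strained. It may need warming, at which retro-aldol cleavage, dehydration to the cyclopentenone or addition from the other carbonyl face can compete. The fallback activates the acceptor instead of the donor. From 18, the acetyl group is converted to its trimethylsilyl enol ether F3 (LiN(i-Pr)2, Me3SiCl, −78 °C). A Mukaiyama aldol addition with TiCl4 at −78 °C then closes the ring within a titanium chelate and returns to the route at 20.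

**Step 16.** Two ketones are reduced in one substrate. The neopentyl C2 ketone may react slowly, and during the long reaction time the C6 ketone may suffer epimerisation at C5 or migration of the alkene. Face selectivity at C6 also depends on the ring conformation. The fallback reduces one carbonyl at a time and never has both ketones present, at the price of carrying one angelate through buffered acidic fluoride, a neutral oxidation and a mild acidic hydride. From 20 the C2 ketone alone is reduced by Me4NBH(OAc)3 to the diol F4. The C2 hydroxyl of F4 is angeloylated under the conditions of step 17 to give the C2 angelate F5. HF·pyridine then frees the C6 hydroxyl and gives the desilylated C2 angelate F6. Dess–Martin oxidation of F6 gives the C6 ketone F7, and the same directed reduction gives the C2 monoangelate F8. A second angeloylation of F8 returns to the route at 27.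

**Step 17.** Forcing conditions at the hindered C2 hydroxyl may cause Z to E isomerisation to the tiglate, or the acylation may stall after the first acyl transfer. The fallback builds the Z alkene on the ester instead of transferring it. From 23, both secondary hydroxyls are acylated with 2-[bis(2,2,2-trifluoroethoxy)phosphoryl]propanoic acid (carbodiimide coupling) to give the bis-phosphonate F9. A Still–Gennari olefination with acetaldehyde (KN(SiMe3)2, 18-crown-6, THF, −78 °C) then gives 27.

## Further compounds

F1 | step 5 | trimethylsilyl enol ether of the conjugate adduct | C[Si](C)(C)OC1=C[C@](C)(C(=C)[Si](C)(C)C)CC=C(C)C1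
F2 | step 8 | 1-iodovinyl analogue of 12 | CC(C)(C)[Si](C)(C)O[C@@H]1CC(C)=CC[C@@](C)(C(I)=C)[C@@H]1[C@H](OC(=O)C(C)C)C(C)C
F3 | step 13 | trimethylsilyl enol ether of the acetyl group of 18 | CC(C)(C)[Si](C)(C)O[C@@H]1CC(C)=CC[C@@](C)(C(=C)O[Si](C)(C)C)[C@@H]1C(=O)C(C)C
F4 | step 16 | 1,3-diol from reduction of 20 at C2 (C6 silyl ether kept) | CC(C)(C)[Si](C)(C)O[C@@H]1CC(C)=CC[C@@]2(C)[C@@H](O)C[C@@](O)(C(C)C)[C@H]12
F5 | step 16 | C2 angelate of F4 | CC(C)(C)[Si](C)(C)O[C@@H]1CC(C)=CC[C@@]2(C)[C@@H](OC(=O)/C(C)=C\C)C[C@@](O)(C(C)C)[C@H]12
F6 | step 16 | desilylated C2 angelate (C6 carbinol) | O[C@@H]1CC(C)=CC[C@@]2(C)[C@@H](OC(=O)/C(C)=C\C)C[C@@](O)(C(C)C)[C@H]12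
F7 | step 16 | C6 ketone carrying the C2 angelate | O=C1CC(C)=CC[C@@]2(C)[C@@H](OC(=O)/C(C)=C\C)C[C@@](O)(C(C)C)[C@H]12
F8 | step 16 | C2 monoangelate with C6 hydroxyl cis to H5 | O[C@H]1CC(C)=CC[C@@]2(C)[C@@H](OC(=O)/C(C)=C\C)C[C@@](O)(C(C)C)[C@H]12
F9 | step 17 | bis{2-[bis(2,2,2-trifluoroethoxy)phosphoryl]propanoate} of 23 | CC(C(=O)O[C@H]1CC(C)=CC[C@@]2(C)[C@@H](OC(=O)C(C)P(=O)(OCC(F)(F)F)OCC(F)(F)F)C[C@@](O)(C(C)C)[C@H]12)P(=O)(OCC(F)(F)F)OCC(F)(F)F
A1 | alternative 1 | (R)-terpinen-4-ol | CC1=CC[C@@](O)(C(C)C)CC1
A2 | alternative 1 | 2-allyl-6-diazo-2-methyl-5-isopropyl-3-(tert-butyldimethylsilyloxy)-5-(triethylsilyloxy)cyclohexanone | C=CC[C@@]1(C)[C@H](O[Si](C)(C)C(C)(C)C)C[C@@](O[Si](CC)(CC)CC)(C(C)C)C(=[N+]=[N-])C1=O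
A3 | alternative 1 | methyl 2-allyl-2-methyl-5-isopropyl-3-(tert-butyldimethylsilyloxy)-5-(triethylsilyloxy)cyclopentanecarboxylate | C=CC[C@@]1(C)[C@H](O[Si](C)(C)C(C)(C)C)C[C@@](O[Si](CC)(CC)CC)(C(C)C)[C@@H]1C(=O)OC
A4 | alternative 2 | (R)-4-(tert-butyldimethylsilyloxy)-2-methylcyclopent-2-en-1-one | CC1=C[C@H](O[Si](C)(C)C(C)(C)C)CC1=O
A5 | alternative 2 | 4-(tert-butyldimethylsilyloxy)-3-(1,3-dithian-2-yl)-2-methyl-2-[(Z)-4-(4-methoxybenzyloxy)-3-methylbut-2-enyl]cyclopentanone | O=C1C[C@@H](O[Si](C)(C)C(C)(C)C)[C@H](C2SCCCS2)[C@@]1(C)C/C=C(C)\COCc1ccc(OC)cc1
A6 | alternative 3 | isoprene | C=CC(C)=C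
A7 | alternative 3 | pentacarbonyl{methoxy[2-methyl-3-(tert-butyldimethylsilyloxy)-5-isopropyl-5-(triethylsilyloxy)cyclopent-1-enyl]carbene}chromium | COC(=[Cr](=C=O)(=C=O)(=C=O)(=C=O)=C=O)C1=C(C)[C@H](O[Si](C)(C)C(C)(C)C)C[C@@]1(O[Si](CC)(CC)CC)C(C)C
A8 | alternative 3 | bicyclo[5.3.0]decadiene C6 methyl enol ether with silyl ethers at C2 and C4 | COC=1CC(C)=CC[C@@]2(C)[C@H](O[Si](C)(C)C(C)(C)C)C[C@@](O[Si](CC)(CC)CC)(C(C)C)C12
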